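**Retrosynthetic overview**
1. Late stage: the C2 angelate and the C20 acetate are put on a (13R)-labda-7,14-diene core. The C7=C8 alkene comes from a C7 ketone through its more substituted enol triflate.
2. Key disconnection: C8–C9 and C5–C10 by an intramolecular Diels–Alder reaction of an acyclic triene. Rings A and B form together in that step and no carbocycle exists before it.
3. Enabling feature: the oxidised angular carbon C20 on quaternary C10. Raised to the ester it makes C9=C10 a dienophile; the C7=C8 alkene of cyclohexene ring B maps onto a 2-silyloxydiene C5=C6–C7(OSi)=C8; ring A (C1–C4, with the C2/C3 cis-diol as acetonide and the C4 gem-dimethyl) is the tether.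
4. The triene comes from a Still–Gennari union of a phosphonate (C1–C8, C10, C17–C20) with an aldehyde made from (R)-linalool (C9, C11–C16; C13 bought).
5. The phosphonate comes from (R)-glyceraldehyde acetonide (C2 bought), prenyl bromide, ethyl vinyl ketone and a phosphonoacetate. C3 is set by Felkin control from C2; C5, C9 and C10 are relayed from C2 in the key step.

Key step: step 11

Remark: positions are given in labdane numbering (C1–C20). The target is read as the (2R,3S,5R,9S,10S,13R) isomer: 5α-H, 9α-H, 10β-CH2OAc, 2α-angeloyloxy, 3α-OH.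

**Step 1**
Reactants: 1 (R)-2,2-dimethyl-1,3-dioxolane-4-carbaldehyde; 2 prenyl bromide
Product: 3 (1S)-1-[(4R)-2,2-dimethyl-1,3-dioxolan-4-yl]-2,2-dimethylbut-3-en-1-ol
Conditions: Zn dust, THF/sat. aq. NH4Cl, 0 °C to rt
Reagents that add atoms: none
Why: Barbier-type reverse prenylation; the allylzinc adds through its γ-carbon in a six-membered transition state, which builds the C4 quaternary carbon, and Felkin–Anh addition anti to the α-oxygen of 1 should set C3 as the anti (S) carbinol.

**Step 2**
Reactants: 3 anti homoallylic alcohol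
Product: 4 (2R,3S)-4,4-dimethylhex-5-ene-1,2,3-triol
Conditions: AcOH/H2O (4:1), 40 °C
Reagents that add atoms: none
Why: Acid-catalysed acetal hydrolysis of a terminal acetonide is fast under conditions that leave the alkene and both stereocentres untouched.

**Step 3**
Reactants: 4 triol
Product: 5 (2S,3S)-1-iodo-4,4-dimethylhex-5-ene-2,3-diol
Conditions: PPh3, imidazole, I2, THF, 0 °C
Reagents that add atoms: iodine, II
Why: Garegg–Samuelsson (Appel-type) iodination should take the unhindered primary hydroxyl in preference to the two secondary ones, one of which is neopentyl.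

**Step 4**
Reactants: 5 iodo diol
Product: 6 (4S,5S)-4-(iodomethyl)-2,2-dimethyl-5-(2-methylbut-3-en-2-yl)-1,3-dioxolane
Conditions: 2,2-dimethoxypropane, PPTS (cat.), CH2Cl2, rt
Reagents that add atoms: 2,2-dimethoxypropane, COC(C)(C)OC
Why: Acid-catalysed transacetalisation of the only 1,2-diol gives the cis-dioxolane, which protects O2 and O3 together and later holds C1 and C4 gauche for ring closure.

**Step 5**
Reactants: 6 iodo acetonide; 7 pent-1-en-3-one (ethyl vinyl ketone)
Product: 8 (E)-6-[(4S,5S)-5-(iodomethyl)-2,2-dimethyl-1,3-dioxolan-4-yl]-6-methylhept-4-en-3-one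
Conditions: 7 (4 equiv), second-generation Hoveyda–Grubbs catalyst (5 mol %), CH2Cl2, 40 °C
Reagents that add atoms: none
Why: Olefin cross-metathesis of a vinyl group on a quaternary carbon (no homodimerisation) with an enone partner should be selective and give the E enone.

**Step 6**
Reactants: 8 enone
Product: 9 tert-butyl{[(2Z,4E)-6-[(4S,5S)-5-(iodomethyl)-2,2-dimethyl-1,3-dioxolan-4-yl]-6-methylhepta-2,4-dien-3-yl]oxy}dimethylsilane
Conditions: TBSOTf, Et3N, CH2Cl2, −78 to 0 °C
Reagents that add atoms: tert-butyldimethylsilyl triflate, CC(C)(C)[Si](C)(C)OS(=O)(=O)C(F)(F)F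
Why: Soft enolisation (silyl triflate and amine) can only occur at the α' methylene because C4 carries no hydrogen, which gives the cross-conjugated 2-silyloxydiene, with the Z enol ether (methyl pointing away from the diene) expected as for ethyl ketones.

**Step 7**
Reactants: 9 silyloxydiene iodide; 10 methyl 2-[bis(2,2,2-trifluoroethoxy)phosphoryl]acetate
Product: 12 methyl 2-[bis(2,2,2-trifluoroethoxy)phosphoryl]-3-{(4R,5S)-5-[(3E,5Z)-5-(tert-butyldimethylsilyloxy)-2-methylhepta-3,5-dien-2-yl]-2,2-dimethyl-1,3-dioxolan-4-yl}propanoate (both epimers at the phosphorus-bearing carbon), via sodium phosphonoacetate 11 (not isolated)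
Conditions: 10, NaH, DMF, 0 °C; then 9, 50 °C
Reagents that add atoms: none
Why: C-alkylation (SN2) of the stabilised phosphonoacetate anion by the primary iodide in a dipolar aprotic solvent forms the C1–C10 bond; the new centre is a mixture that is erased in step 10.

**Step 8**
Reactants: 13 (R)-(−)-linalool
Product: 14 triethyl{[(3R)-3,7-dimethylocta-1,6-dien-3-yl]oxy}silane
Conditions: TESOTf, 2,6-lutidine, CH2Cl2, −78 to 0 °C
Reagents that add atoms: triethylsilyl triflate, CC[Si](CC)(CC)OS(=O)(=O)C(F)(F)F
Why: Silylation of the hindered tertiary allylic alcohol with a silyl triflate and a hindered pyridine base leaves C13 untouched.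

**Step 9**
Reactants: 14 linalool triethylsilyl ether
Product: 16 (4R)-4-methyl-4-(triethylsilyloxy)hex-5-enal, via ozonide 15 (not isolated)
Conditions: O3 (1 equiv, Sudan red 7B end point), CH2Cl2, −78 °C; then PPh3, −78 °C to rt
Reagents that add atoms: ozone, [O-][O+]=O
Why: Ozonolysis with one equivalent of ozone should cleave the electron-rich trisubstituted alkene much faster than the hindered monosubstituted vinyl group, and reductive work-up gives the aldehyde.

**Step 10**
Reactants: 12 phosphonate; 16 aldehyde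
Product: 18 methyl (2Z,6R)-2-{[(4R,5S)-5-[(3E,5Z)-5-(tert-butyldimethylsilyloxy)-2-methylhepta-3,5-dien-2-yl]-2,2-dimethyl-1,3-dioxolan-4-yl]methyl}-6-methyl-6-(triethylsilyloxy)octa-2,7-dienoate, via potassium phosphonate carbanion 17 (not isolated)
Conditions: KN(SiMe3)2 (0.98 equiv), 18-crown-6, THF, −78 °C; then 16
Reagents that add atoms: none
Why: Still–Gennari variant of the Horner–Wadsworth–Emmons olefination; the electron-poor bis(trifluoroethyl) phosphonate with a dissociated potassium counter-ion eliminates quickly from the kinetic adduct and should give the Z trisubstituted enoate (ester cis to C11), while silyl enol ether, acetonide and silyl ether tolerate the base at −78 °C.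

**Step 11**
Reactants: 18 triene
Product: 20 methyl (13R)-2α,3α-(isopropylidenedioxy)-7-oxo-13-(triethylsilyloxy)labd-14-en-20-oate (trans-decalin; 5α-H; 9α-H; 8α-H with C17 β), via silyl enol ether cycloadduct 19 (not isolated)
Conditions: toluene (0.01 M), BHT (cat.), 180 °C, sealed base-washed tube; then THF, 1 M aq. HCl, 0 °C
Reagents that add atoms: none
Why: Thermal, concerted but asynchronous normal-demand [4+2] cycloaddition in which the HOMO of the 2-silyloxydiene (largest coefficient at C8) meets the LUMO of the Z enoate (largest coefficient at C9), so the orientation forced by the tether is also the electronically matched "para" one; the closest known reaction type is the intramolecular Diels–Alder reaction of 1,3,9-decatrienes that carry a 2-silyloxydiene, which gives decalins with an angular carbonyl group. Ring B is closed by the cycloaddition itself (both new σ bonds, boat-like six-membered transition state) and ring A by the C5–C10 bond across the four-atom tether C1–C4 in the fused mode with a chair-like tether. At C9 and C10 the cis relation of C11 and C20 is passed on suprafacially from the Z alkene; the trans ring fusion (C5 against C10) follows from the ester lying endo and the tether exo; the absolute sense at C5, C9 and C10 is controlled by C2, whose acetonide oxygen stays equatorial on the chair-like tether and so avoids the syn-axial clash with the endo ester and the axial C4 methyl that attack on the other face would impose; C8 is of no consequence because it becomes sp2 in step 12. The step needs endo over exo selectivity, π-facial selectivity and chemoselectivity over the C14=C15 vinyl group: the first rests on secondary overlap of the ester together with the tether bias from the gem-dimethyl group and the cis-dioxolane, the second on C2, the third on the vinyl group being unactivated and remote. Dilute acid then cleaves only the silyl enol ether (protonation at C6) and should leave the tertiary silyl ether and the acetonide.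

**Step 12**
Reactants: 20 ketone
Product: 22 methyl (13R)-2α,3α-(isopropylidenedioxy)-13-(triethylsilyloxy)-7-(trifluoromethylsulfonyloxy)labda-7,14-dien-20-oate, via lithium enolate 21 (not isolated)
Conditions: LiN(SiMe3)2 (0.95 equiv), THF, −78 to 23 °C (equilibration); then PhNTf2, 0 to 23 °C
Reagents that add atoms: N-phenylbis(trifluoromethanesulfonimide), O=S(=O)(N(c1ccccc1)S(=O)(=O)C(F)(F)F)C(F)(F)F
Why: Enol triflate formation under thermodynamic control; with a slight deficiency of base the lithium enolates equilibrate through the remaining ketone toward the more substituted C7=C8 enolate (the ester has no α-hydrogen; the C8 centre is erased), which the triflimide then traps.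

**Step 13**
Reactants: 22 enol triflate
Product: 23 methyl (13R)-2α,3α-(isopropylidenedioxy)-13-(triethylsilyloxy)labda-7,14-dien-20-oate
Conditions: Pd(OAc)2 (5 mol %), PPh3, n-Bu3N, HCO2H, DMF, 60 °C
Reagents that add atoms: none
Why: Palladium-catalysed formate reduction of an enol triflate; oxidative addition to zerovalent palladium, formate exchange, loss of CO2 and reductive elimination give the C7=C8 alkene with hydrogen at C7, without touching the ester, the silyl ether or the vinyl group.

**Step 14**
Reactants: 23 diene ester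
Product: 24 (13R)-2α,3α-(isopropylidenedioxy)-13-(triethylsilyloxy)labda-7,14-dien-20-ol
Conditions: LiAlH4, THF, 0 °C to rt
Reagents that add atoms: none
Why: Hydride reduction of the hindered angular methyl ester to the neopentyl primary alcohol; acetonide, silyl ether and isolated alkenes are inert to LiAlH4.

**Step 15**
Reactants: 24 primary alcohol
Product: 25 (13R)-2α,3α-(isopropylidenedioxy)-13-(triethylsilyloxy)labda-7,14-dien-20-yl acetate
Conditions: Ac2O, pyridine, DMAP (cat.), CH2Cl2, rt
Reagents that add atoms: acetic anhydride, CC(=O)OC(C)=O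
Why: DMAP-catalysed acylation of the only free hydroxyl.

**Step 16**
Reactants: 25 acetate
Product: 26 (13R)-2α,3α,13-trihydroxylabda-7,14-dien-20-yl acetate
Conditions: PPTS, MeOH, 45 °C
Reagents that add atoms: none
Why: Mild acid-catalysed transacetalisation and solvolysis in methanol should remove the acetonide and the tertiary triethylsilyl ether together while the primary acetate survives; the weak acid is chosen so that the tertiary allylic C13 alcohol is not ionised.

**Step 17**
Reactants: 26 triol acetate; 27 angelic acid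
Product: 29 (13R)-20-acetoxy-2α-angeloyloxylabda-7,14-diene-3α,13-diol (the target), via mixed anhydride 28 (not isolated)
Conditions: 27, 2,4,6-trichlorobenzoyl chloride, Et3N, toluene, rt; then 26, 75 °C (no DMAP)
Reagents that add atoms: none
Why: Yamaguchi esterification through the mixed anhydride without a nucleophilic catalyst, which should avoid Z to E isomerisation of the angelate; the equatorial C2 hydroxyl reacts, while the axial neopentyl C3 hydroxyl and the tertiary C13 hydroxyl are too hindered.

**Compound list**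
1 | (R)-2,2-dimethyl-1,3-dioxolane-4-carbaldehyde | O=C[C@H]1COC(C)(C)O1 | starting material
2 | prenyl bromide (1-bromo-3-methylbut-2-ene) | CC(C)=CCBr | starting material
3 | (1S)-1-[(4R)-2,2-dimethyl-1,3-dioxolan-4-yl]-2,2-dimethylbut-3-en-1-ol | C=CC(C)(C)[C@H](O)[C@H]1COC(C)(C)O1 | intermediate
4 | (2R,3S)-4,4-dimethylhex-5-ene-1,2,3-triol | C=CC(C)(C)[C@H](O)[C@H](O)CO | intermediate
5 | (2S,3S)-1-iodo-4,4-dimethylhex-5-ene-2,3-diol | C=CC(C)(C)[C@H](O)[C@H](O)CI | intermediate
6 | (4S,5S)-4-(iodomethyl)-2,2-dimethyl-5-(2-methylbut-3-en-2-yl)-1,3-dioxolane | C=CC(C)(C)[C@@H]1OC(C)(C)O[C@@H]1CI | intermediate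
7 | pent-1-en-3-one (ethyl vinyl ketone) | C=CC(=O)CC | starting material
8 | (E)-6-[(4S,5S)-5-(iodomethyl)-2,2-dimethyl-1,3-dioxolan-4-yl]-6-methylhept-4-en-3-one | CCC(=O)/C=C/C(C)(C)[C@@H]1OC(C)(C)O[C@@H]1CI | intermediate
9 | tert-butyl{[(2Z,4E)-6-[(4S,5S)-5-(iodomethyl)-2,2-dimethyl-1,3-dioxolan-4-yl]-6-methylhepta-2,4-dien-3-yl]oxy}dimethylsilane | C/C=C(O[Si](C)(C)C(C)(C)C)/C=C/C(C)(C)[C@@H]1OC(C)(C)O[C@@H]1CI | intermediate
10 | methyl 2-[bis(2,2,2-trifluoroethoxy)phosphoryl]acetate | COC(=O)CP(=O)(OCC(F)(F)F)OCC(F)(F)F | starting material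
11 | sodium salt of 10 (not isolated) | COC(=O)[CH-]P(=O)(OCC(F)(F)F)OCC(F)(F)F.[Na+] | intermediate
12 | methyl 2-[bis(2,2,2-trifluoroethoxy)phosphoryl]-3-{(4R,5S)-5-[(3E,5Z)-5-(tert-butyldimethylsilyloxy)-2-methylhepta-3,5-dien-2-yl]-2,2-dimethyl-1,3-dioxolan-4-yl}propanoate (epimers at C2 of the propanoate) | C/C=C(O[Si](C)(C)C(C)(C)C)/C=C/C(C)(C)[C@@H]1OC(C)(C)O[C@@H]1CC(C(=O)OC)P(=O)(OCC(F)(F)F)OCC(F)(F)F | intermediate
13 | (R)-(−)-linalool, (3R)-3,7-dimethylocta-1,6-dien-3-ol | C=C[C@](C)(O)CCC=C(C)C | starting material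
14 | triethyl{[(3R)-3,7-dimethylocta-1,6-dien-3-yl]oxy}silane | C=C[C@](C)(O[Si](CC)(CC)CC)CCC=C(C)C | intermediate
15 | secondary ozonide of 14: 3,3-dimethyl-5-[(3R)-3-methyl-3-(triethylsilyloxy)pent-4-enyl]-1,2,4-trioxolane (not isolated) | C=C[C@](C)(O[Si](CC)(CC)CC)CCC1OOC(C)(C)O1 | intermediate
16 | (4R)-4-methyl-4-(triethylsilyloxy)hex-5-enal | C=C[C@](C)(O[Si](CC)(CC)CC)CCC=O | intermediate
17 | potassium salt of 12 (not isolated) | C/C=C(O[Si](C)(C)C(C)(C)C)/C=C/C(C)(C)[C@@H]1OC(C)(C)O[C@@H]1C[C-](C(=O)OC)P(=O)(OCC(F)(F)F)OCC(F)(F)F.[K+] | intermediate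
18 | methyl (2Z,6R)-2-{[(4R,5S)-5-[(3E,5Z)-5-(tert-butyldimethylsilyloxy)-2-methylhepta-3,5-dien-2-yl]-2,2-dimethyl-1,3-dioxolan-4-yl]methyl}-6-methyl-6-(triethylsilyloxy)octa-2,7-dienoate | C/C=C(O[Si](C)(C)C(C)(C)C)/C=C/C(C)(C)[C@@H]1OC(C)(C)O[C@@H]1C/C(C(=O)OC)=C/CC[C@@](C)(O[Si](CC)(CC)CC)C=C | intermediate
19 | methyl (13R)-7-(tert-butyldimethylsilyloxy)-2α,3α-(isopropylidenedioxy)-13-(triethylsilyloxy)labda-6,14-dien-20-oate, 5α-H, 9α-H, 8α-H (not isolated) | C=C[C@](C)(O[Si](CC)(CC)CC)CC[C@H]1[C@@H](C)C(O[Si](C)(C)C(C)(C)C)=C[C@H]2C(C)(C)[C@@H]3OC(C)(C)O[C@@H]3C[C@]12C(=O)OC | intermediate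
20 | methyl (13R)-2α,3α-(isopropylidenedioxy)-7-oxo-13-(triethylsilyloxy)labd-14-en-20-oate, 5α-H, 9α-H, 8α-H | C=C[C@](C)(O[Si](CC)(CC)CC)CC[C@H]1[C@@H](C)C(=O)C[C@H]2C(C)(C)[C@@H]3OC(C)(C)O[C@@H]3C[C@]12C(=O)OC | intermediate
21 | lithium C7=C8 enolate of 20 (not isolated) | C=C[C@](C)(O[Si](CC)(CC)CC)CC[C@H]1C(C)=C([O-])C[C@H]2C(C)(C)[C@@H]3OC(C)(C)O[C@@H]3C[C@]12C(=O)OC.[Li+] | intermediate
22 | methyl (13R)-2α,3α-(isopropylidenedioxy)-13-(triethylsilyloxy)-7-(trifluoromethylsulfonyloxy)labda-7,14-dien-20-oate | C=C[C@](C)(O[Si](CC)(CC)CC)CC[C@H]1C(C)=C(OS(=O)(=O)C(F)(F)F)C[C@H]2C(C)(C)[C@@H]3OC(C)(C)O[C@@H]3C[C@]12C(=O)OC | intermediate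
23 | methyl (13R)-2α,3α-(isopropylidenedioxy)-13-(triethylsilyloxy)labda-7,14-dien-20-oate | C=C[C@](C)(O[Si](CC)(CC)CC)CC[C@H]1C(C)=CC[C@H]2C(C)(C)[C@@H]3OC(C)(C)O[C@@H]3C[C@]12C(=O)OC | intermediate
24 | (13R)-2α,3α-(isopropylidenedioxy)-13-(triethylsilyloxy)labda-7,14-dien-20-ol | C=C[C@](C)(O[Si](CC)(CC)CC)CC[C@H]1C(C)=CC[C@H]2C(C)(C)[C@@H]3OC(C)(C)O[C@@H]3C[C@]12CO | intermediate
25 | (13R)-2α,3α-(isopropylidenedioxy)-13-(triethylsilyloxy)labda-7,14-dien-20-yl acetate | C=C[C@](C)(O[Si](CC)(CC)CC)CC[C@H]1C(C)=CC[C@H]2C(C)(C)[C@@H]3OC(C)(C)O[C@@H]3C[C@]12COC(C)=O | intermediate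
26 | (13R)-2α,3α,13-trihydroxylabda-7,14-dien-20-yl acetate | C=C[C@](C)(O)CC[C@H]1C(C)=CC[C@H]2C(C)(C)[C@H](O)[C@H](O)C[C@]12COC(C)=O | intermediate
27 | angelic acid, (Z)-2-methylbut-2-enoic acid | C/C=C(/C)C(=O)O | starting material
28 | (Z)-2-methylbut-2-enoic 2,4,6-trichlorobenzoic anhydride (not isolated) | C/C=C(/C)C(=O)OC(=O)c1c(Cl)cc(Cl)cc1Cl | intermediate
29 | (2R,3S,5R,9S,10S,13R)-20-acetoxy-2-[(Z)-2-methylbut-2-enoyloxy]labda-7,14-diene-3,13-diol | C=C[C@](C)(O)CC[C@H]1C(C)=CC[C@H]2C(C)(C)[C@H](O)[C@H](OC(=O)/C(C)=C\C)C[C@]12COC(C)=O | target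

**Step count and risks**
Total steps: 17. Longest linear sequence: 15 steps (steps 1–7 and 10–17, from 1); steps 8 and 9 form the side branch.

The three steps most likely to fail:

Step 7. The displacement at the β-alkoxy, β-branched primary iodide by the weakly nucleophilic fluorinated phosphonoacetate anion may be too slow, so that loss of the silyl enol ether on prolonged heating competes. The fallback replaces the iodide by a far more reactive electrophile reached through an oxygen nucleophile. It sets out from 9: displacement with CsOAc and 18-crown-6 in DMF should give the primary acetate F1; reductive deacylation with i-Bu2AlH at −78 °C, which spares the silyl enol ether, should give the primary alcohol F2; Tf2O and 2,6-lutidine at −78 °C should give the primary triflate F3; F3 is then alkylated at 0 °C in THF with the sodium salt 11. The fallback comes back to the route at 12.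

Step 11. The cycloaddition of the hindered trisubstituted enoate may be so slow that decomposition of the silyl enol ether, or erosion of endo and facial selectivity at high temperature, takes over. The fallback raises the activation of the dienophile by changing the oxidation level of C20. It sets out from 18: i-Bu2AlH at −78 °C should give the Z allylic alcohol F4, and MnO2 the Z enal F5, which is used at once to avoid Z to E isomerisation. The enal should cyclise in toluene at 80–110 °C through the same endo transition state to the silyl enol ether aldehyde F6. Dilute HCl in THF then gives the keto aldehyde F7, Pinnick oxidation (NaClO2, NaH2PO4, 2-methylbut-2-ene) the keto acid F8, and Me3SiCHN2 in methanol/toluene the methyl ester. The fallback comes back to the route at 20.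

Step 12. Enolisation may go to C6 instead of C8, or equilibration may stay incomplete, so that the C6=C7 enol triflate forms and the alkene ends up in the wrong position. The fallback reaches the alkene by anti elimination instead of by enolate trapping. It sets out from 20: NaOMe in MeOH should epimerise C8 to the equatorial 8α-methyl ketone F9; LiBH(s-Bu)3 at −78 °C should attack from the equatorial side and give the axial 7α-alcohol F10; dehydration with the sulfurane Ph2S[OC(CF3)2Ph]2 at rt should then proceed by anti-periplanar loss of the axial tertiary H8β and the axial hydroxyl toward the more substituted alkene. The fallback comes back to the route at 23.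

**Further compounds**
F1 | step 7 | {(4R,5S)-5-[(3E,5Z)-5-(tert-butyldimethylsilyloxy)-2-methylhepta-3,5-dien-2-yl]-2,2-dimethyl-1,3-dioxolan-4-yl}methyl acetate | C/C=C(O[Si](C)(C)C(C)(C)C)/C=C/C(C)(C)[C@@H]1OC(C)(C)O[C@@H]1COC(C)=O
F2 | step 7 | {(4R,5S)-5-[(3E,5Z)-5-(tert-butyldimethylsilyloxy)-2-methylhepta-3,5-dien-2-yl]-2,2-dimethyl-1,3-dioxolan-4-yl}methanol | C/C=C(O[Si](C)(C)C(C)(C)C)/C=C/C(C)(C)[C@@H]1OC(C)(C)O[C@@H]1CO
F3 | step 7 | {(4R,5S)-5-[(3E,5Z)-5-(tert-butyldimethylsilyloxy)-2-methylhepta-3,5-dien-2-yl]-2,2-dimethyl-1,3-dioxolan-4-yl}methyl trifluoromethanesulfonate | C/C=C(O[Si](C)(C)C(C)(C)C)/C=C/C(C)(C)[C@@H]1OC(C)(C)O[C@@H]1COS(=O)(=O)C(F)(F)F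
F4 | step 11 | Z allylic alcohol from 18 (CH2OH in place of CO2Me) | C/C=C(O[Si](C)(C)C(C)(C)C)/C=C/C(C)(C)[C@@H]1OC(C)(C)O[C@@H]1C/C(CO)=C/CC[C@@](C)(O[Si](CC)(CC)CC)C=C
F5 | step 11 | Z enal from 18 (CHO in place of CO2Me) | C/C=C(O[Si](C)(C)C(C)(C)C)/C=C/C(C)(C)[C@@H]1OC(C)(C)O[C@@H]1C/C(C=O)=C/CC[C@@](C)(O[Si](CC)(CC)CC)C=C
F6 | step 11 | (13R)-7-(tert-butyldimethylsilyloxy)-2α,3α-(isopropylidenedioxy)-13-(triethylsilyloxy)labda-6,14-dien-20-al | C=C[C@](C)(O[Si](CC)(CC)CC)CC[C@H]1[C@@H](C)C(O[Si](C)(C)C(C)(C)C)=C[C@H]2C(C)(C)[C@@H]3OC(C)(C)O[C@@H]3C[C@]12C=O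
F7 | step 11 | (13R)-2α,3α-(isopropylidenedioxy)-7-oxo-13-(triethylsilyloxy)labd-14-en-20-al | C=C[C@](C)(O[Si](CC)(CC)CC)CC[C@H]1[C@@H](C)C(=O)C[C@H]2C(C)(C)[C@@H]3OC(C)(C)O[C@@H]3C[C@]12C=O
F8 | step 11 | (13R)-2α,3α-(isopropylidenedioxy)-7-oxo-13-(triethylsilyloxy)labd-14-en-20-oic acid | C=C[C@](C)(O[Si](CC)(CC)CC)CC[C@H]1[C@@H](C)C(=O)C[C@H]2C(C)(C)[C@@H]3OC(C)(C)O[C@@H]3C[C@]12C(=O)O
F9 | step 12 | C8 epimer of 20 (8β-H, C17 α and equatorial) | C=C[C@](C)(O[Si](CC)(CC)CC)CC[C@H]1[C@H](C)C(=O)C[C@H]2C(C)(C)[C@@H]3OC(C)(C)O[C@@H]3C[C@]12C(=O)OC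
F10 | step 12 | methyl (13R)-7α-hydroxy-2α,3α-(isopropylidenedioxy)-13-(triethylsilyloxy)labd-14-en-20-oate (8β-H) | C=C[C@](C)(O[Si](CC)(CC)CC)CC[C@H]1[C@H](C)[C@H](O)C[C@H]2C(C)(C)[C@@H]3OC(C)(C)O[C@@H]3C[C@]12C(=O)OC
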